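## Retrosynthetic overview
1. The only strategic bond is C6–C7, in the middle of the unfunctionalised chain (C22 + C6 = C28). There is no stereocentre and no ring is formed, because the phenyl ring is bought.
2. C7–C28 half: docosan-1-ol 1 gives docosanal 2, which condenses with tritylhydrazine hydrochloride 3 to the N-trityl hydrazone 4.
3. C1–C6 half: benzyl 6-bromohexanoate 5, which already carries the benzyl ester.
4. Key step: in the lithium azo anion 6 of 4, the former formyl carbon acts as a docosyl C1 carbanion equivalent. It displaces bromide from 5, joining two natively electrophilic carbons. The azo ester 7 then loses N2 and trityl in the same flask to give target 8.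

Assumption: the target has no stereocentre and no stereogenic double bond, so it is one achiral compound and no enantiocontrol is needed.
Assumption: tritylhydrazine hydrochloride 3 and benzyl 6-bromohexanoate 5 are bought as catalogue compounds.

## Route

Step 1
Reactants: 1 docosan-1-ol (behenyl alcohol)
Product: 2 docosanal
Conditions: IBX (1.5 equiv), EtOAc, 80 °C, 4 h; cool, filter, concentrate
Reagents that add atoms: none
Why: IBX oxidation (iodine(V) ligand exchange, then reductive elimination) stops at the aldehyde because no hydrate pathway is available, hot EtOAc keeps the waxy C22 alcohol dissolved while IBX and its reduced form stay insoluble and are filtered off, and no stereocentre is created.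

Step 2
Reactants: 2 docosanal; 3 tritylhydrazine hydrochloride
Product: 4 docosanal N-tritylhydrazone, E at C=N
Conditions: NaOAc (1.1 equiv), THF–EtOH 1:1, 40 °C → rt, Ar
Reagents that add atoms: tritylhydrazine hydrochloride (3), Cl.NNC(c1ccccc1)(c1ccccc1)c1ccccc1
Why: Hydrazone condensation, in which the unhindered terminal NH2 (an α-effect nucleophile) adds to the aldehyde and loses water under NaOAc/AcOH buffering too mild to ionise the N–trityl bond, giving the less crowded E isomer, whose geometry is erased in step 3 and which carries no stereocentre.

Step 3
Reactants: 4 docosanal N-tritylhydrazone (1.1 equiv); 5 benzyl 6-bromohexanoate (1.0 equiv)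
Product: 8 benzyl octacosanoate, via lithium azo anion 6 (not isolated), via trityl azo ester 7 (not isolated)
Conditions: n-BuLi (1.0 equiv relative to 4), THF, −40 °C; 5, DMPU, −40 → 0 °C; then EtSH (10 equiv), 0 °C → rt (N2 evolution)
Reagents that add atoms: benzyl 6-bromohexanoate (5), BrCCCCCC(=O)OCc1ccccc1
Why: Azo-anion reductive alkylation of a trityl hydrazone (Baldwin–Adlington type, aldehyde as alkyl-carbanion equivalent), in which N-deprotonation gives the ambident anion 6 whose nitrogen is shielded by trityl, so the former formyl carbon attacks the primary C–Br of 5 by SN2 faster than the ester at ≤0 °C, and azo compound 7 then fragments homolytically on warming into Ph3C•, N2 and a secondary alkyl radical that takes H from EtSH, turning the transient racemic C7 centre into CH2 so that no stereocentre remains.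

## Compound list
1 | docosan-1-ol | CCCCCCCCCCCCCCCCCCCCCCO | starting material
2 | docosanal | CCCCCCCCCCCCCCCCCCCCCC=O | intermediate
3 | tritylhydrazine hydrochloride | Cl.NNC(c1ccccc1)(c1ccccc1)c1ccccc1 | starting material
4 | (E)-docosanal N-tritylhydrazone | CCCCCCCCCCCCCCCCCCCCC/C=N/NC(c1ccccc1)(c1ccccc1)c1ccccc1 | intermediate
5 | benzyl 6-bromohexanoate | BrCCCCCC(=O)OCc1ccccc1 | starting material
6 | lithium azo anion, the N-lithio salt of 4 (not isolated) | [Li+].CCCCCCCCCCCCCCCCCCCCC/C=N/[N-]C(c1ccccc1)(c1ccccc1)c1ccccc1 | intermediate
7 | trityl azo ester, benzyl 7-[(E)-trityldiazenyl]octacosanoate, racemic at C7 (not isolated) | CCCCCCCCCCCCCCCCCCCCCC(CCCCCC(=O)OCc1ccccc1)/N=N/C(c1ccccc1)(c1ccccc1)c1ccccc1 | intermediate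
8 | benzyl octacosanoate | CCCCCCCCCCCCCCCCCCCCCCCCCCCC(=O)OCc1ccccc1 | target

## Totals
Total step count: 3. Longest linear sequence: 3 (1 → 2 → 4 → 8).

## Steps most likely to fail

**Step 3 (highest risk).**
- The stabilised anion 6 may displace a primary bromide only slowly.
- Ester attack could then compete.
- Proton transfer from 7 to 6 could also compete, tautomerising 7 to a ketone hydrazone.
- The radical pair from 7 can recombine in the solvent cage or disproportionate to an alkene.

The fallback sets out from docosanal 2 and comes back at target 8. It separates bond formation from defunctionalisation. Compound 2 is thioacetalised with propane-1,3-dithiol and BF3·OEt2 in CH2Cl2 to 2-henicosyl-1,3-dithiane F1. This is lithiated with n-BuLi in THF at −20 °C and alkylated with 5 at −78 °C in THF/DMPU, where the hindered dithianyl anion takes the primary bromide in preference to the ester. The product is the stable, isolable benzyl 6-(2-henicosyl-1,3-dithian-2-yl)hexanoate F2. Both C–S bonds of F2 are then reduced with Bu3SnH/AIBN in refluxing toluene to give 8. This reagent spares the benzyl ester, which Raney nickel would endanger.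

**Step 2.**
- The quality or supply of 3 may be poor.
- Partial detritylation is possible.
- The N–H hydrazone can autoxidise.

The fallback sets out from 2 and comes back at 4. It builds the N–N–C array in the opposite order from bulk chemicals. Compound 2 is added slowly to excess hydrazine hydrate in THF–EtOH, the excess suppressing azine formation, to give docosanal hydrazone F3. After the hydrazine is removed, F3 is N-tritylated at its terminal NH2 with trityl chloride and Et3N in CH2Cl2 at 0 °C to give 4.

**Step 1.**
- The C22 alcohol dissolves poorly.
- The aldehyde may over-oxidise or trimerise during handling.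

The fallback sets out from 1 and comes back at 2. It replaces alcohol oxidation with substitution followed by elimination. Compound 1 is converted with 48% HBr/H2SO4 at reflux into 1-bromodocosane F4. F4 is O-alkylated onto anhydrous trimethylamine N-oxide in DMSO–THF at 50 °C. The alkoxyammonium salt eliminates trimethylamine to give 2, and over-oxidation is impossible on this path.

## Further compounds
F1 | step 3 | 2-henicosyl-1,3-dithiane | CCCCCCCCCCCCCCCCCCCCCC1SCCCS1
F2 | step 3 | benzyl 6-(2-henicosyl-1,3-dithian-2-yl)hexanoate | CCCCCCCCCCCCCCCCCCCCCC1(CCCCCC(=O)OCc2ccccc2)SCCCS1
F3 | step 2 | (E)-docosanal hydrazone | CCCCCCCCCCCCCCCCCCCCC/C=N/N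
F4 | step 1 | 1-bromodocosane | CCCCCCCCCCCCCCCCCCCCCCBr
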